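Numbering: C1 is the lactone carbonyl and C26 the terminal methyl. The target is the all-syn (5S,7R,9R,11R) compound and has one ring.
Enabling feature: the only ring is the six-membered lactone O–C1(=O)–C2=C3–C4–C5. Its cis C2=C3 alkene sits between the acyl group on the C5 oxygen and the C4 methylene on C5, which amounts to an acrylate and an allyl group joined end to end.
Retrosynthetic cuts: C2=C3 (ring-closing metathesis), then O–C1 (acrylate ester), then C4–C5, C6–C7, C8–C9 and C10–C11 (four aldehyde allylations). These lead back to hexadecanal, allyl acetate and acryloyl chloride.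
Forward order: the chain grows linearly C11 → C9 → C7 → C5 by cycles of allylation and ozonolysis–reduction, the C5 alcohol is acylated, the lactone ring closes in the penultimate step, and acid then frees the triol.
Stereochemistry: all four carbinol centres come from catalyst control, with the same (S)-ligated iridium catalyst adding allyl to the Si face of each aldehyde. The metathesis creates no stereocentre, and ring size fixes the cis alkene.

Key step: step 11

Remark on the chemistry: (S)-Cl,MeO-BIPHEP is taken to be the ligand antipode that directs allyl to the Si face of unbranched aliphatic aldehydes. All four allylations need this same face because the polyol is all-syn.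

Step 1
Reactants: 1 hexadecanal; 2 allyl acetate
Product: 3 (4R)-nonadec-1-en-4-ol
Conditions: [Ir(cod)Cl]2 (2.5 mol %), (S)-Cl,MeO-BIPHEP (5 mol %), 4-chloro-3-nitrobenzoic acid (10 mol %), Cs2CO3 (20 mol %), iPrOH (2 equiv), THF, 100 °C, sealed tube
Reagents that add atoms: allyl acetate (compound 2), C=CCOC(C)=O
Why: Krische carbonyl allylation by transfer hydrogenation, in which isopropanol serves as reductant, allyl acetate ionises to an allyliridium species, and its sigma-allyl form adds to the aldehyde through a closed chair transition state whose (S)-ligand exposes the Si face, which should set C11 as R.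

Step 2
Reactants: 3 (4R)-nonadec-1-en-4-ol
Product: 5 (3R)-octadecane-1,3-diol, via secondary ozonide 4 (not isolated)
Conditions: O3, CH2Cl2, −78 °C; then MeOH, NaBH4, −78 °C to rt
Reagents that add atoms: ozone, [O-][O+]=O
Why: Ozonolysis with reductive NaBH4 work-up cleaves the only alkene to the primary alcohol without touching the C11 carbinol, and stopping at the alcohol avoids isolating an elimination-prone β-hydroxy aldehyde.

Step 3
Reactants: 5 (3R)-octadecane-1,3-diol; 2 allyl acetate
Product: 7 (4S,6R)-henicos-1-ene-4,6-diol, via (3R)-3-hydroxyoctadecanal 6 (not isolated)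
Conditions: [Ir(cod)Cl]2 (2.5 mol %), (S)-Cl,MeO-BIPHEP (5 mol %), 4-chloro-3-nitrobenzoic acid (10 mol %), Cs2CO3 (20 mol %), THF (1 M), 100 °C, sealed tube
Reagents that add atoms: allyl acetate (compound 2), C=CCOC(C)=O
Why: Site-selective Krische allylation at the alcohol oxidation level, known for unprotected 1,3-glycols, in which the primary carbinol is dehydrogenated much faster than the secondary one, the transient aldehyde 6 is trapped at once by the allyliridium species, and the (S)-ligand again imposes Si-face attack, which should set C9 syn to C11 under catalyst control.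

Step 4
Reactants: 7 (4S,6R)-henicos-1-ene-4,6-diol
Product: 8 (4S,6R)-2,2-dimethyl-6-pentadecyl-4-(prop-2-en-1-yl)-1,3-dioxane
Conditions: 2,2-dimethoxypropane, PPTS (cat.), CH2Cl2, rt
Reagents that add atoms: 2,2-dimethoxypropane, COC(C)(C)OC
Why: Acid-catalysed transacetalisation of a syn-1,3-diol gives the chair dioxane with both side chains equatorial, masks C9 and C11 in one operation, allows any anti isomer to be removed by chromatography, and lets the syn relationship be checked by the 13C acetonide method.

Step 5
Reactants: 8 (4S,6R)-2,2-dimethyl-6-pentadecyl-4-(prop-2-en-1-yl)-1,3-dioxane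
Product: 10 2-[(4S,6R)-2,2-dimethyl-6-pentadecyl-1,3-dioxan-4-yl]ethan-1-ol, via secondary ozonide 9 (not isolated)
Conditions: O3, CH2Cl2, −78 °C; then MeOH, NaBH4, −78 °C to rt
Reagents that add atoms: ozone, [O-][O+]=O
Why: Ozonolysis with NaBH4 work-up shortens the allyl group to the C8–C7 hydroxyethyl arm under conditions to which the acetonide is inert.

Step 6
Reactants: 10 2-[(4S,6R)-2,2-dimethyl-6-pentadecyl-1,3-dioxan-4-yl]ethan-1-ol; 2 allyl acetate
Product: 12 (2S)-1-[(4S,6R)-2,2-dimethyl-6-pentadecyl-1,3-dioxan-4-yl]pent-4-en-2-ol, via dioxanylacetaldehyde 11 (not isolated)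
Conditions: [Ir(cod)Cl]2 (2.5 mol %), (S)-Cl,MeO-BIPHEP (5 mol %), 4-chloro-3-nitrobenzoic acid (10 mol %), Cs2CO3 (20 mol %), THF, 100 °C, sealed tube
Reagents that add atoms: allyl acetate (compound 2), C=CCOC(C)=O
Why: Krische allylation from the alcohol oxidation level, well precedented for acetonide-bearing 1,3-polyol chains, keeps aldehyde 11 at a low transient concentration so that β-elimination is suppressed, while the (S)-catalyst overrides the weak bias of the β-alkoxy centre and adds allyl to the Si face, which should set C7 syn to C9.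

Step 7
Reactants: 12 (2S)-1-[(4S,6R)-2,2-dimethyl-6-pentadecyl-1,3-dioxan-4-yl]pent-4-en-2-ol
Product: 13 tert-butyl({(2S)-1-[(4R,6R)-2,2-dimethyl-6-pentadecyl-1,3-dioxan-4-yl]pent-4-en-2-yl}oxy)dimethylsilane (C7 TBS ether of 12; the dioxane C4 descriptor changes by priority only)
Conditions: TBSCl, imidazole, DMF, rt
Reagents that add atoms: tert-butyldimethylsilyl chloride, CC(C)(C)[Si](C)(C)Cl
Why: Imidazole-promoted silylation of the only free hydroxyl gives an ether stable to ozone, borohydride and mild base, which keeps the C7 oxygen distinct from the C5 oxygen to be acylated later and can leave together with the acetonide in the last step.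

Step 8
Reactants: 13 C7 TBS ether
Product: 15 (3S)-3-[(tert-butyldimethylsilyl)oxy]-4-[(4R,6R)-2,2-dimethyl-6-pentadecyl-1,3-dioxan-4-yl]butan-1-ol, via secondary ozonide 14 (not isolated)
Conditions: O3, CH2Cl2, −78 °C; then MeOH, NaBH4, −78 °C to rt
Reagents that add atoms: ozone, [O-][O+]=O
Why: Ozonolysis with NaBH4 work-up converts the terminal alkene into the C5 primary alcohol, and neither the silyl ether nor the acetonide reacts under these cold, neutral to mildly basic conditions.

Step 9
Reactants: 15 (3S)-3-[(tert-butyldimethylsilyl)oxy]-4-[(4R,6R)-2,2-dimethyl-6-pentadecyl-1,3-dioxan-4-yl]butan-1-ol; 2 allyl acetate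
Product: 17 (4S,6S)-6-[(tert-butyldimethylsilyl)oxy]-7-[(4R,6R)-2,2-dimethyl-6-pentadecyl-1,3-dioxan-4-yl]hept-1-en-4-ol, via β-silyloxy aldehyde 16 (not isolated)
Conditions: [Ir(cod)Cl]2 (2.5 mol %), (S)-Cl,MeO-BIPHEP (5 mol %), 4-chloro-3-nitrobenzoic acid (10 mol %), Cs2CO3 (20 mol %), THF, 100 °C, sealed tube
Reagents that add atoms: allyl acetate (compound 2), C=CCOC(C)=O
Why: A fourth Krische allylation from the alcohol oxidation level, precedented for β-silyloxy alcohols in iterative polyol synthesis, generates aldehyde 16 only transiently and adds allyl to its Si face under control of the (S)-ligand, which should set C5 (S by the priority rules) syn to C7 and install C4 and C3 at the same time.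

Step 10
Reactants: 17 (4S,6S)-6-[(tert-butyldimethylsilyl)oxy]-7-[(4R,6R)-2,2-dimethyl-6-pentadecyl-1,3-dioxan-4-yl]hept-1-en-4-ol; 18 acryloyl chloride
Product: 19 (4S,6R)-6-[(tert-butyldimethylsilyl)oxy]-7-[(4R,6R)-2,2-dimethyl-6-pentadecyl-1,3-dioxan-4-yl]hept-1-en-4-yl prop-2-enoate
Conditions: iPr2NEt, DMAP (cat.), CH2Cl2, −78 °C to 0 °C
Reagents that add atoms: acryloyl chloride (compound 18), C=CC(=O)Cl
Why: DMAP-catalysed esterification of the only free hydroxyl with an acid chloride at low temperature limits polymerisation and conjugate addition, brings in C1 and C2, and leaves the C5–O bond intact so that the configuration is retained.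

Step 11
Reactants: 19 (4S,6R)-6-[(tert-butyldimethylsilyl)oxy]-7-[(4R,6R)-2,2-dimethyl-6-pentadecyl-1,3-dioxan-4-yl]hept-1-en-4-yl prop-2-enoate
Product: 20 (6S)-6-{(2R)-2-[(tert-butyldimethylsilyl)oxy]-3-[(4R,6R)-2,2-dimethyl-6-pentadecyl-1,3-dioxan-4-yl]propyl}-5,6-dihydro-2H-pyran-2-one
Conditions: RuCl2(=CHPh)(PCy3)(H2IMes) (second-generation Grubbs catalyst, 5 mol %), CH2Cl2 (about 2 mM), reflux, argon sparge
Reagents that add atoms: none
Why: The benzylidene first exchanges with the unhindered, electron-rich terminal alkene of the allyl arm to place ruthenium on C3, this alkylidene adds to the tethered acrylate C=C in an intramolecular [2+2] step, and cycloreversion of the ruthenacyclobutane forms C2=C3 and releases Ru=CH2, which carries the chain while ethene escapes. The closest known reaction type is the ring-closing metathesis of acrylates of homoallylic alcohols to 5,6-dihydro-2H-pyran-2-ones, a standard use of this catalyst. The one ring formed, O–C1(=O)–C2=C3–C4–C5, closes as a six-membered ring by alkene–alkene metathesis with the new double bond endocyclic, so only the cis geometry can be accommodated. No stereocentre is created, and C5, C7, C9 and C11 take no part in any bond change. The step needs ring closure to outrun intermolecular dimerisation and needs a catalyst able to engage an electron-poor alkene; high dilution, removal of ethene at reflux and the N-heterocyclic carbene ligand secure both. The substrate holds only these two alkenes and no free hydroxyl, so no other metathesis partner or chelating group competes.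

Step 12
Reactants: 20 protected lactone
Product: 21 (6S)-6-[(2R,4R,6R)-2,4,6-trihydroxyhenicosyl]-5,6-dihydro-2H-pyran-2-one (target)
Conditions: 48 % aq HF, MeCN, 0 °C to rt
Reagents that add atoms: none
Why: Acidic global deprotection, in which aqueous HF cleaves the Si–O bond (driven by Si–F bond strength) and hydrolyses the acetonide in the same pot, uses a non-nucleophilic acidic medium that should leave the unsaturated lactone intact, avoids base-induced conjugate addition of the C7 hydroxyl to C3, and breaks no bond to a stereocentre.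

Compound list
1 | hexadecanal | CCCCCCCCCCCCCCCC=O | starting material
2 | allyl acetate | C=CCOC(C)=O | starting material
3 | (4R)-nonadec-1-en-4-ol | CCCCCCCCCCCCCCC[C@@H](O)CC=C | intermediate
4 | secondary ozonide of 3, (2R)-1-(1,2,4-trioxolan-3-yl)heptadecan-2-ol, trioxolane carbon unassigned | CCCCCCCCCCCCCCC[C@@H](O)CC1OCOO1 | intermediate
5 | (3R)-octadecane-1,3-diol | CCCCCCCCCCCCCCC[C@@H](O)CCO | intermediate
6 | (3R)-3-hydroxyoctadecanal | CCCCCCCCCCCCCCC[C@@H](O)CC=O | intermediate
7 | (4S,6R)-henicos-1-ene-4,6-diol (syn) | CCCCCCCCCCCCCCC[C@@H](O)C[C@@H](O)CC=C | intermediate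
8 | (4S,6R)-2,2-dimethyl-6-pentadecyl-4-(prop-2-en-1-yl)-1,3-dioxane | CCCCCCCCCCCCCCC[C@@H]1C[C@H](CC=C)OC(C)(C)O1 | intermediate
9 | secondary ozonide of 8, (4R,6R)-2,2-dimethyl-6-pentadecyl-4-[(1,2,4-trioxolan-3-yl)methyl]-1,3-dioxane, trioxolane carbon unassigned | CCCCCCCCCCCCCCC[C@@H]1C[C@H](CC2OCOO2)OC(C)(C)O1 | intermediate
10 | 2-[(4S,6R)-2,2-dimethyl-6-pentadecyl-1,3-dioxan-4-yl]ethan-1-ol | CCCCCCCCCCCCCCC[C@@H]1C[C@H](CCO)OC(C)(C)O1 | intermediate
11 | 2-[(4R,6R)-2,2-dimethyl-6-pentadecyl-1,3-dioxan-4-yl]acetaldehyde | CCCCCCCCCCCCCCC[C@@H]1C[C@H](CC=O)OC(C)(C)O1 | intermediate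
12 | (2S)-1-[(4S,6R)-2,2-dimethyl-6-pentadecyl-1,3-dioxan-4-yl]pent-4-en-2-ol | CCCCCCCCCCCCCCC[C@@H]1C[C@H](C[C@@H](O)CC=C)OC(C)(C)O1 | intermediate
13 | tert-butyl({(2S)-1-[(4R,6R)-2,2-dimethyl-6-pentadecyl-1,3-dioxan-4-yl]pent-4-en-2-yl}oxy)dimethylsilane | CCCCCCCCCCCCCCC[C@@H]1C[C@H](C[C@@H](O[Si](C)(C)C(C)(C)C)CC=C)OC(C)(C)O1 | intermediate
14 | secondary ozonide of 13 (other centres as in 13, trioxolane carbon unassigned) | CCCCCCCCCCCCCCC[C@@H]1C[C@H](C[C@@H](O[Si](C)(C)C(C)(C)C)CC2OCOO2)OC(C)(C)O1 | intermediate
15 | (3S)-3-[(tert-butyldimethylsilyl)oxy]-4-[(4R,6R)-2,2-dimethyl-6-pentadecyl-1,3-dioxan-4-yl]butan-1-ol | CCCCCCCCCCCCCCC[C@@H]1C[C@H](C[C@@H](O[Si](C)(C)C(C)(C)C)CCO)OC(C)(C)O1 | intermediate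
16 | (3R)-3-[(tert-butyldimethylsilyl)oxy]-4-[(4R,6R)-2,2-dimethyl-6-pentadecyl-1,3-dioxan-4-yl]butanal | CCCCCCCCCCCCCCC[C@@H]1C[C@H](C[C@@H](O[Si](C)(C)C(C)(C)C)CC=O)OC(C)(C)O1 | intermediate
17 | (4S,6S)-6-[(tert-butyldimethylsilyl)oxy]-7-[(4R,6R)-2,2-dimethyl-6-pentadecyl-1,3-dioxan-4-yl]hept-1-en-4-ol | CCCCCCCCCCCCCCC[C@@H]1C[C@H](C[C@@H](O[Si](C)(C)C(C)(C)C)C[C@@H](O)CC=C)OC(C)(C)O1 | intermediate
18 | acryloyl chloride | C=CC(=O)Cl | starting material
19 | (4S,6R)-6-[(tert-butyldimethylsilyl)oxy]-7-[(4R,6R)-2,2-dimethyl-6-pentadecyl-1,3-dioxan-4-yl]hept-1-en-4-yl prop-2-enoate | CCCCCCCCCCCCCCC[C@@H]1C[C@H](C[C@@H](O[Si](C)(C)C(C)(C)C)C[C@@H](OC(=O)C=C)CC=C)OC(C)(C)O1 | intermediate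
20 | (6S)-6-{(2R)-2-[(tert-butyldimethylsilyl)oxy]-3-[(4R,6R)-2,2-dimethyl-6-pentadecyl-1,3-dioxan-4-yl]propyl}-5,6-dihydro-2H-pyran-2-one | CCCCCCCCCCCCCCC[C@@H]1C[C@H](C[C@@H](O[Si](C)(C)C(C)(C)C)C[C@@H]2CC=CC(=O)O2)OC(C)(C)O1 | intermediate
21 | (6S)-6-[(2R,4R,6R)-2,4,6-trihydroxyhenicosyl]-5,6-dihydro-2H-pyran-2-one | CCCCCCCCCCCCCCC[C@@H](O)C[C@@H](O)C[C@@H](O)C[C@@H]1CC=CC(=O)O1 | target

Total step count: 12. Longest linear sequence: 12 steps from hexadecanal.

Steps most likely to fail

**Step 3 (allylation of the unprotected diol).**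
- The secondary C11 carbinol may be dehydrogenated in competition with the primary one.
- The transient β-hydroxy aldehyde may dehydrate or undergo retro-aldol cleavage.
- Facial control at C9 may be incomplete.

The fallback replaces catalyst control by substrate control. It sets out from 3 and comes back at 7. Alcohol 3 is treated with Boc2O and DMAP to give tert-butyl (4R)-nonadec-1-en-4-yl carbonate F1. IBr in toluene at −85 °C then triggers the Bartlett–Smith iodocarbonate cyclisation. Its chair transition state with both substituents equatorial should give the syn product (4R,6R)-4-(iodomethyl)-6-pentadecyl-1,3-dioxan-2-one F2. K2CO3 in methanol cleaves the carbonate and closes the epoxide to (2R)-1-[(2R)-oxiran-2-yl]heptadecan-2-ol F3. Vinylmagnesium bromide with catalytic CuI opens the epoxide at its CH2 terminus and delivers 7.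

**Step 9 (fourth allylation next to the silyl ether).**
- At 100 °C with carbonate base the silyl group may migrate from the C7 to the C5 oxygen.
- The silyloxy group may be lost by β-elimination from the transient aldehyde.
- The β-stereocentre may erode catalyst control.

The fallback moves to a stoichiometric chiral allylborane at low temperature. It sets out from 15 and comes back at 17. Dess–Martin periodinane oxidises 15 to aldehyde 16, which is isolated this time. Brown allylboration with (−)-Ipc2B(allyl) of the (+)-α-pinene series, which attacks the Si face, is run in Et2O at −78 °C. It should give the diisopinocampheylborinate of 17 F4, and NaOH/H2O2 work-up releases 17.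

**Step 12 (global deprotection on the finished lactone).**
- Acid may promote conjugate addition of the freed C7 hydroxyl to C3. The syn C5/C7 relationship favours this.
- The lactone may open.
- Acetonide hydrolysis may stall.

The fallback inverts the order of events so that the unsaturated lactone never meets acid. It sets out from 19 and comes back at 21. Aqueous HF in MeCN removes both protecting groups from the acrylate to give (4S,6R,8R,10R)-6,8,10-trihydroxypentacos-1-en-4-yl prop-2-enoate F5. The same ring-closing metathesis with RuCl2(=CHPh)(PCy3)(H2IMes) in dilute CH2Cl2 tolerates free hydroxyls and runs under neutral conditions. It then forms C2=C3 and gives 21 directly.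

Further compounds
F1 | step 3 | tert-butyl (4R)-nonadec-1-en-4-yl carbonate | CCCCCCCCCCCCCCC[C@@H](OC(=O)OC(C)(C)C)CC=C
F2 | step 3 | (4R,6R)-4-(iodomethyl)-6-pentadecyl-1,3-dioxan-2-one | CCCCCCCCCCCCCCC[C@@H]1C[C@H](CI)OC(=O)O1
F3 | step 3 | (2R)-1-[(2R)-oxiran-2-yl]heptadecan-2-ol | CCCCCCCCCCCCCCC[C@@H](O)C[C@@H]1CO1
F4 | step 9 | diisopinocampheylborinate of 17 | CCCCCCCCCCCCCCC[C@@H]1C[C@H](C[C@@H](O[Si](C)(C)C(C)(C)C)C[C@@H](OB([C@@H]2C[C@@H]3C[C@H]([C@H]2C)C3(C)C)[C@@H]2C[C@@H]3C[C@H]([C@H]2C)C3(C)C)CC=C)OC(C)(C)O1
F5 | step 12 | (4S,6R,8R,10R)-6,8,10-trihydroxypentacos-1-en-4-yl prop-2-enoate | CCCCCCCCCCCCCCC[C@@H](O)C[C@@H](O)C[C@@H](O)C[C@@H](OC(=O)C=C)CC=C
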